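Per part of target, Friday's flask at −25 °C has lost 0.134 part of substrate elsewhere by its last reading, while Wednesday's at 10 °C has lost 3.45 by its first, far more.

common to all: free catalyst 0.11 mol%
- Friday's: substrate 0.10 mM; temperature −25 °C; run made earlier
- Wednesday's: substrate 0.15 mM; temperature 10 °C; run made earlier
- teal: substrate 0.20 mM; temperature 0 °C; time 2.0 min
- ochre: substrate 0.20 mM; temperature 20 °C; time 2.0 min
- red: substrate 0.20 mM; temperature −20 °C; time 2.0 min
- amber: substrate 0.20 mM; temperature 40 °C; time 2.0 min

Friday's run (percent of the substrate charged)

| time / min | target / % | substrate / % |
|---|---|---|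
| 0.500 | 15 | 85 |
| 0.833 | 20 | 78 |
| 1.33 | 27 | 62 |
| 3.00 | 50 | 40 |
| 5.00 | 67 | 24 |

Wednesday's run (percent of the substrate charged)

| time / s | target / % | substrate / % |
|---|---|---|
| 10.0 | 11 | 51 |
| 15.0 | 16 | 41 |
| 30.0 | 14 | 25 |
| 60.0 | 11 | 3 |

(each reading ± 2 percentage points)



- the flask with the highest amount of target, in percent of the substrate charged ("all alike" if they lie within 1.5 percentage points) (teal / ochre / red / amber / all alike)
- final target, as a percentage of the substrate charged, in teal
- final target, as a percentage of the substrate charged, in ochre
- final target, as a percentage of the substrate charged, in red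
- final target, as a percentage of the substrate charged, in amber

I call this number the leak ratio; it is the inverse of a selectivity factor. I assume that target is made through the free catalyst and that the leak doesn't need it. The loading is fixed, so on that assumption [free catalyst] follows the charge and, at one temperature, the leak ratio falls as the charge rises. As read from the two runs, the leak ratio at equal charge and loading doubles every 6.64 K, and this rise in temperature is the doubling step that I carry.

Red, at −20 °C with twice Friday's charge, then reckons at a leak ratio of 0.113, so I expect 89.8 % of what reacts there to become target. Amber comes out at 59.3, far above red, so I pick red. Friday's last reading puts the first-order constant of its substrate loss at 0.285 min⁻¹. Doubling that for red gives 61.2 % target at 2.0 min. Friday's target is still rising at its last reading, so I leave its decay out.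

The weak link is that red is warmer than Friday's flask. Per unit of charge, the target part of the constant grows by a factor of 2.40 between the runs. Scaling it to red's temperature lifts my figure to 64.6 %, and I commit to that.

The forecast also names red, with 42 % there, 22 % in teal, 1.5 % in ochre and 0.2 % in amber. It differs from my reckoning on the charge, holding “so the 0.20 mM charge doesn't matter”, and its red stands lower than mine.

The flasks give red first, with 67.4 % target in red, 29.7 % in teal, 6.59 % in ochre and 1.95 % in amber.

    substrate + free catalyst → free catalyst + target (k = 1.53 × 10⁵ L mol⁻¹ s⁻¹, Ea = 29.0 kJ mol⁻¹)
    substrate → side product (k = 0.00137 s⁻¹, Ea = 76.0 kJ mol⁻¹)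
    substrate → uncatalysed product (k = 0.0129 s⁻¹, Ea = 67.0 kJ mol⁻¹)
    free catalyst → spent catalyst (k = 0.0315 s⁻¹, Ea = 82.0 kJ mol⁻¹)
    target ⇌ isomer of the product (K = 1.40, k = 0.00662 s⁻¹, Ea = 86.0 kJ mol⁻¹, ΔH = −2.00 kJ mol⁻¹)
    (constants at 0 °C)

From red to amber the making of target speeds up by a factor of 14, and the loss of substrate to side product by 1000. Counting the isomer of the product with target, red's leak ratio at 1.00 min stands at 0.115. In the neighbour, a repeat of amber at 15 °C, the doubling step gives a leak ratio of 4.37, so 18.6 % of the charge should end as target and isomer. That flask holds 20.9 %, of which 8.95 % is target.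

(The data were computed for substances that don't exist; noise was put on by code.)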